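**Plan**

1. Retrosynthesis: first the two benzyl–O bonds (catechol protection), then in one cut the C1–C2 bond of the 20-methylhenicosyl chain together with the acyl O–CH2 bond, giving an aroyl bromide, formaldehyde and 19-methylicos-1-ene. The alkene is cut at C11–C12 and C16–C17 into 11-bromoundec-1-ene, 1,5-dibromopentane and isopentylmagnesium bromide.
2. Forward, chain: two copper-catalysed sp3–sp3 couplings (iso-C5 + C5, then + C11) give the C21 terminal alkene. Forward, arene: 2,3-dihydroxybenzoic acid (benzene ring bought intact, no ring is made) is benzylated and converted into the acyl bromide.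
3. Key event: acyl bromide, formaldehyde and alkene are joined in one flask. The bromomethyl ester forms first, then a nickel hydride adds it anti-Markovnikov across the terminal alkene, which completes the whole C22 ester skeleton.
4. Enabling feature: the O–CH2 carbon (chain C1) bound to the ester oxygen. As Br–CH2–O–C(=O)Ar that oxygen stabilises a radical at C1, and the unbranched C2–C3 beside it is the footprint of a terminal alkene. Bromide, alkene and benzyl groups are the helpers; the first two are consumed in the event, the last leave in the final step.
5. Stereochemistry: none to set (no stereocentre, no stereogenic double bond); only linear regiochemistry matters. Hydrogenolysis then frees the catechol.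

Key step: step 5

Remark: the alcohol part is read as 20-methylhenicosan-1-ol (iso-C22); the target is achiral.

**Step 1**
Reactants: 1 isopentylmagnesium bromide (3-methylbutylmagnesium bromide); 2 1,5-dibromopentane (3 equiv)
Product: 3 1-bromo-8-methylnonane
Conditions: Li2CuCl4 (cat.), THF, −10 °C → rt; surplus 2 removed by distillation
Reagents that add atoms: none
Why: Copper-catalysed Grignard–alkyl bromide cross-coupling (Kochi type), in which the excess of dibromide should make mono-alkylation dominant and the volatile surplus is easily distilled off.

**Step 2**
Reactants: 3 1-bromo-8-methylnonane; 4 11-bromoundec-1-ene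
Product: 6 19-methylicos-1-ene, via (8-methylnonyl)magnesium bromide 5 (not isolated)
Conditions: Mg, THF, reflux; then 4, Li2CuCl4 (cat.), THF, −10 °C → rt
Reagents that add atoms: none
Why: A second Kochi-type copper-catalysed sp3–sp3 coupling, in which the primary bromide reacts and the remote terminal alkene is untouched; the saturated hydrocarbon by-products are inert in later steps.

**Step 3**
Reactants: 7 2,3-dihydroxybenzoic acid
Product: 9 2,3-bis(benzyloxy)benzoic acid, via benzyl 2,3-bis(benzyloxy)benzoate 8 (not isolated)
Conditions: BnBr, K2CO3, acetone, reflux; then NaOH, MeOH/H2O, reflux; HCl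
Reagents that add atoms: benzyl bromide, BrCc1ccccc1
Why: Williamson benzylation of both phenols and the carboxylate, then saponification that should cleave only the benzyl ester because aryl benzyl ethers are inert to hydroxide.

**Step 4**
Reactants: 9 2,3-bis(benzyloxy)benzoic acid
Product: 10 2,3-bis(benzyloxy)benzoyl bromide
Conditions: (COBr)2, DMF (cat.), CH2Cl2, 0 °C → rt; evaporated and used crude
Reagents that add atoms: oxalyl bromide, O=C(Br)C(=O)Br
Why: Vilsmeier-type activation of the acid (oxalyl halide with catalytic DMF) should give the acyl bromide under anhydrous conditions with only volatile by-products.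

**Step 5**
Reactants: 10 2,3-bis(benzyloxy)benzoyl bromide; 11 paraformaldehyde; 6 19-methylicos-1-ene
Product: 13 20-methylhenicosyl 2,3-bis(benzyloxy)benzoate, via bromomethyl 2,3-bis(benzyloxy)benzoate 12 (not isolated)
Conditions: (i) (CH2O)n, ZnBr2 (cat.), CH2Cl2, 0 °C → rt, evaporate; (ii) 6, NiBr2·glyme (cat.), bis(oxazoline) ligand (cat.), (EtO)3SiH, K3PO4·H2O, DMA/THF, rt
Reagents that add atoms: none
Why: In stage (i) formaldehyde activated by ZnBr2 is acylated by 10 and takes up bromide, the established way to bromomethyl esters, to give 12. In stage (ii) a nickel hydride formed from the nickel bromide, the hydrosilane and phosphate inserts the terminal C=C of 6 so that nickel sits on the unsubstituted carbon, while Ni(I) abstracts bromine from 12 to give the radical ArCO2CH2•, stabilised by the lone pair of the ester oxygen; capture of this radical at nickel and reductive elimination from Ni(III) should form the CH2–CH2 bond. The closest known reaction type is the nickel-catalysed hydroalkylation of terminal olefins with α-bromoalkyl carboxylates generated in the flask from an aldehyde and an acyl bromide (aldehyde/acyl bromide/olefin/hydrosilane coupling), of which formaldehyde is the parent aldehyde. No ring is closed and no stereocentre is created, so a racemic or achiral bis(oxazoline) suffices. The step needs linear regioselectivity, which the monosubstituted alkene secures because hydrometalation places nickel at the unhindered terminal carbon and the saturated isopropyl end offers no second site, and it needs the C–Br bond of 12 to react in preference to its acyl C–O bond and the benzyl ethers, which the weak, oxygen-activated C–Br bond should secure at room temperature.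

**Step 6**
Reactants: 13 20-methylhenicosyl 2,3-bis(benzyloxy)benzoate
Product: 14 Gentiside A
Conditions: H2 (1 atm), Pd/C, EtOAc/THF, rt
Reagents that add atoms: none
Why: Palladium-catalysed hydrogenolysis should cleave both aryl benzyl ethers to free the catechol, while the alkyl benzoate and the saturated chain are inert.

**Compound list** (no compound has a stereocentre or a stereogenic double bond)

1 | isopentylmagnesium bromide (3-methylbutylmagnesium bromide) | CC(C)CC[Mg]Br | starting material
2 | 1,5-dibromopentane | BrCCCCCBr | starting material
3 | 1-bromo-8-methylnonane | CC(C)CCCCCCCBr | intermediate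
4 | 11-bromoundec-1-ene | C=CCCCCCCCCCBr | starting material
5 | (8-methylnonyl)magnesium bromide | CC(C)CCCCCCC[Mg]Br | intermediate
6 | 19-methylicos-1-ene | CC(C)CCCCCCCCCCCCCCCCC=C | intermediate
7 | 2,3-dihydroxybenzoic acid | OC(=O)c1cccc(O)c1O | starting material
8 | benzyl 2,3-bis(benzyloxy)benzoate | O=C(OCc1ccccc1)c1cccc(OCc2ccccc2)c1OCc1ccccc1 | intermediate
9 | 2,3-bis(benzyloxy)benzoic acid | OC(=O)c1cccc(OCc2ccccc2)c1OCc1ccccc1 | intermediate
10 | 2,3-bis(benzyloxy)benzoyl bromide | BrC(=O)c1cccc(OCc2ccccc2)c1OCc1ccccc1 | intermediate
11 | paraformaldehyde (source of formaldehyde; SMILES of the monomer) | C=O | starting material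
12 | bromomethyl 2,3-bis(benzyloxy)benzoate | BrCOC(=O)c1cccc(OCc2ccccc2)c1OCc1ccccc1 | intermediate
13 | 20-methylhenicosyl 2,3-bis(benzyloxy)benzoate | CC(C)CCCCCCCCCCCCCCCCCCCOC(=O)c1cccc(OCc2ccccc2)c1OCc1ccccc1 | intermediate
14 | Gentiside A (20-methylhenicosyl 2,3-dihydroxybenzoate) | CC(C)CCCCCCCCCCCCCCCCCCCOC(=O)c1cccc(O)c1O | target

**Totals**

Total step count: 6. Longest linear sequence: 4 steps (1 → 2 → 5 → 6, or 3 → 4 → 5 → 6).

**Steps most likely to fail**

1. Step 5. The bromomethyl ester may be consumed by hydrolysis or by plain reduction to the methyl ester before the alkylnickel captures it. Benzyl ethers may be lost under the Lewis acid of stage (i), and the alkene may isomerise. The fallback sets out from 6 and comes back at 13. Linear-selective rhodium-catalysed hydroformylation of 6 (Rh(acac)(CO)2, BiPhePhos, CO/H2, toluene, 80 °C) would form the same C1–C2 bond by CO insertion and give 20-methylhenicosanal F1. Reduction with NaBH4 (MeOH/THF) would give 20-methylhenicosan-1-ol F2. Steglich esterification of F2 with acid 9 (DCC, DMAP, CH2Cl2) would give 13, and step 6 follows.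

2. Step 4. Benzyl groups may be lost through the HBr set free beside the ortho-benzyloxy group, and the acyl bromide may hydrolyse on handling. The fallback sets out from 9 and comes back at 12, and avoids both the acyl bromide and the Lewis acid. O-Alkylation of the carboxylate of 9 with chloromethyl chlorosulfate under phase transfer (NaHCO3, Bu4NHSO4, CH2Cl2/H2O, rt) would give chloromethyl 2,3-bis(benzyloxy)benzoate F3. Finkelstein exchange with LiBr in acetone would give 12, here isolated, which enters stage (ii) of step 5.

3. Step 2. Wurtz homocoupling and protonation of the Grignard reagent, or incomplete coupling, may give hydrocarbon mixtures that are hard to separate from the alkene. The fallback sets out from 3 and comes back at 6. Displacement of bromide in 3 by sodium benzenesulfinate (DMF, 80 °C) would give (8-methylnonyl) phenyl sulfone F4. Deprotonation (n-BuLi, THF, −78 °C) and alkylation with 4 would give [(19-methylicos-1-en-12-yl)sulfonyl]benzene F5, a polar and easily purified intermediate. Reductive desulfonylation (Na/Hg, Na2HPO4, MeOH/THF) would give 6 with the terminal alkene untouched.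

**Further compounds**

F1 | step 5 | 20-methylhenicosanal | CC(C)CCCCCCCCCCCCCCCCCCC=O
F2 | step 5 | 20-methylhenicosan-1-ol | CC(C)CCCCCCCCCCCCCCCCCCCO
F3 | step 4 | chloromethyl 2,3-bis(benzyloxy)benzoate | ClCOC(=O)c1cccc(OCc2ccccc2)c1OCc1ccccc1
F4 | step 2 | (8-methylnonyl) phenyl sulfone | CC(C)CCCCCCCS(=O)(=O)c1ccccc1
F5 | step 2 | [(19-methylicos-1-en-12-yl)sulfonyl]benzene | CC(C)CCCCCCC(CCCCCCCCCC=C)S(=O)(=O)c1ccccc1
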